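**Retrosynthetic overview**

1. Numbering (germacrane): ring C1–C10; C11/C12/C13 = butenolide α-carbon, lactone C=O, CH2OAc; C14 = CH2OH on C10; C15 = CH3 on C4. Endgame from macrocycle 28: cleave the O6/O8 silylene and the O12 silyl ether, oxidise C12 to close the butenolide (last ring), acylate O8, free O14.
2. Key disconnection C1–C10: the C1–C10 oxirane is a 2-vinyl-oxirane (C1 is an allylic CH on the cis C2=C3 alkene; C10 is a fully substituted oxirane carbon bearing C9 and C14H2O). This is the retron of an allylic sulfonium ylide plus a ketone; run intramolecularly on keto-sulfonium salt 25 it closes the ten-membered carbocycle and the oxirane in one operation and sets C1 and C10.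
3. What shapes the precursor: the cis C2=C3 alkene and the cis C4–C5 oxirane bend the chain; the syn O6/O8 pair across sp2 C7 is tied into a temporary six-membered silylene ring; C12 is held at the alcohol level (no acidic butenolide); C2–C3 is carried as an alkyne until two steps before.
4. Seco chain: C6–C7 by Nozaki–Hiyama–Kishi union of epoxy aldehyde 5 (C1–C6; Sonogashira, Sharpless epoxidation) with alkenyl triflate 13 (C7–C14; asymmetric glyoxylate–ene, Dieckmann). The temporary tetronate ring fixes the C7=C11 geometry and tells C12 from C13.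
5. Ring order: C4–C5 oxirane → tetronate (temporary, opened by reduction) → silylene (temporary) → ten-membered ring + C1–C10 oxirane (key step) → butenolide.

Key step: step 17

Remark: (Z)-3-iodobut-2-en-1-ol (1) and 3-[(tert-butyldimethylsilyl)oxy]propanoic acid (10) are taken as catalogue compounds; the acid in the C8 ester of the target is (R)-2-methylbutanoic acid.

**Route**

Step 1
Reactants: 1 (Z)-3-iodobut-2-en-1-ol; 2 4-methoxybenzyl propargyl ether
Product: 3 (Z)-6-[(4-methoxybenzyl)oxy]-3-methylhex-2-en-4-yn-1-ol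
Conditions: PdCl2(PPh3)2 (cat.), CuI (cat.), Et3N, THF, 23 °C
Reagents that add atoms: none
Why: Sonogashira coupling of an alkenyl iodide goes with retention of the Z geometry and tolerates the free alcohol, so the alkyne (C3) ends up cis to CH2OH (C6) as the cis C4–C5 oxirane needs.

Step 2
Reactants: 3 (Z)-enynol
Product: 4 [(2S,3R)-3-{3-[(4-methoxybenzyl)oxy]prop-1-yn-1-yl}-3-methyloxiran-2-yl]methanol
Conditions: Ti(OiPr)4, L-(+)-diethyl tartrate, tBuOOH, 4 Å molecular sieves, CH2Cl2, −20 °C
Reagents that add atoms: tert-butyl hydroperoxide, CC(C)(C)OO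
Why: Sharpless asymmetric epoxidation of the primary Z-allylic alcohol; the L-(+)-tartrate catalyst should deliver oxygen to the face that gives the (2S,3R)-epoxy alcohol (C4 R, C5 S of the target), the conjugated alkyne staying untouched.

Step 3
Reactants: 4 epoxy alcohol
Product: 5 (2R,3R)-3-{3-[(4-methoxybenzyl)oxy]prop-1-yn-1-yl}-3-methyloxirane-2-carbaldehyde
Conditions: Dess–Martin periodinane, NaHCO3, CH2Cl2, 0 °C; used at once
Reagents that add atoms: none
Why: Buffered Dess–Martin oxidation turns a 2,3-epoxy alcohol into the epoxy aldehyde without epimerising C5 (the descriptor changes only by priority).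

Step 4
Reactants: 6 2-methylprop-2-en-1-ol
Product: 7 tert-butyl[(2-methylprop-2-en-1-yl)oxy]diphenylsilane
Conditions: tBuPh2SiCl, imidazole, DMF, 23 °C
Reagents that add atoms: tert-butyl(chloro)diphenylsilane, CC(C)(C)[Si](Cl)(c1ccccc1)c1ccccc1
Why: Routine silylation of a primary alcohol; the bulky silyl group later shields the CH2–O hydrogens in the ene step and protects O14 to the end.

Step 5
Reactants: 7 methallyl silyl ether; 8 ethyl glyoxylate
Product: 9 ethyl (2S)-4-{[(tert-butyldiphenylsilyl)oxy]methyl}-2-hydroxypent-4-enoate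
Conditions: (S)-BINOL (cat.), TiCl2(OiPr)2 (cat.), 4 Å molecular sieves, CH2Cl2, −30 °C
Reagents that add atoms: none
Why: BINOL–titanium-catalysed asymmetric glyoxylate–ene reaction of a 1,1-disubstituted alkene; the (S)-BINOL catalyst should set C8 as S, hydrogen is taken from the methyl group, and the shifted 1,1-disubstituted alkene is the masked C10 ketone.

Step 6
Reactants: 9 hydroxy ester; 10 3-[(tert-butyldimethylsilyl)oxy]propanoic acid
Product: 11 ethyl (2S)-2-({3-[(tert-butyldimethylsilyl)oxy]propanoyl}oxy)-4-{[(tert-butyldiphenylsilyl)oxy]methyl}pent-4-enoate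
Conditions: DCC, DMAP (cat.), CH2Cl2, 0 → 23 °C
Reagents that add atoms: none
Why: Steglich esterification of the secondary α-hydroxy ester; no stereocentre is touched.

Step 7
Reactants: 11 diester
Product: 12 (5S)-3-{[(tert-butyldimethylsilyl)oxy]methyl}-5-(2-{[(tert-butyldiphenylsilyl)oxy]methyl}prop-2-en-1-yl)-4-hydroxyfuran-2(5H)-one
Conditions: LiN(SiMe3)2 (2.2 equiv), THF, −78 → −20 °C; then 1 M aq. HCl
Reagents that add atoms: none
Why: Dieckmann condensation of an α-acyloxy ester: the C11 ester enolate attacks the C7 ester (5-exo-trig) to give the 3-substituted tetronic acid, whose ring locks C13 cis to C8 on the future C7=C11 alkene; the low temperature is chosen to limit β-elimination of the silyloxy group and deprotonation at C8.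

Step 8
Reactants: 12 tetronic acid
Product: 13 (2S)-4-{[(tert-butyldimethylsilyl)oxy]methyl}-2-(2-{[(tert-butyldiphenylsilyl)oxy]methyl}prop-2-en-1-yl)-5-oxo-2,5-dihydrofuran-3-yl trifluoromethanesulfonate
Conditions: Tf2O, Et3N, CH2Cl2, −78 °C
Reagents that add atoms: trifluoromethanesulfonic anhydride, O=S(=O)(OS(=O)(=O)C(F)(F)F)C(F)(F)F
Why: O-Triflation of the vinylogous acid gives the 4-triflyloxybutenolide, a standard alkenyl electrophile for nickel/chromium coupling.

Step 9
Reactants: 13 alkenyl triflate; 5 epoxy aldehyde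
Product: 15 (5S)-3-{[(tert-butyldimethylsilyl)oxy]methyl}-5-(2-{[(tert-butyldiphenylsilyl)oxy]methyl}prop-2-en-1-yl)-4-[(S)-hydroxy{(2S,3R)-3-[3-(4-methoxybenzyloxy)prop-1-yn-1-yl]-3-methyloxiran-2-yl}methyl]furan-2(5H)-one, via alkenylchromium dichloride 14 (not isolated)
Conditions: CrCl2 (excess), NiCl2 (cat.), DMF, 23 °C
Reagents that add atoms: none
Why: Nozaki–Hiyama–Kishi coupling; the non-chelating alkenylchromium should add to the α,β-epoxy aldehyde in the polar Felkin–Anh/Cornforth sense (anti to the oxirane C–O bond), which sets C6 as S (erythro to C5), and the lactone cannot move to O6 because C13 is trans to C6.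

Step 10
Reactants: 15 coupled butenolide
Product: 17 seco-triol (C6–OH / C8–OH / C13–OH free; C12–OTBS; C14–OTBDPS; C1–OPMB; C2≡C3; C10=CH2), via lactol 16 (not isolated)
Conditions: iBu2AlH (excess), CH2Cl2, −78 → −40 °C; aq. potassium sodium tartrate
Reagents that add atoms: none
Why: DIBAL reduction of an α,β-unsaturated γ-lactone through the lactol to the Z-ene-1,4-diol frees O8 and C13–OH and keeps the ring-derived alkene geometry; the lactone is the only carbonyl group present.

Step 11
Reactants: 17 seco-triol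
Product: 18 C13 mono-acetate of 17
Conditions: AcCl (1 equiv), 2,4,6-collidine, CH2Cl2, −78 °C
Reagents that add atoms: acetyl chloride, CC(Cl)=O
Why: Selective acylation of the primary allylic alcohol over the two hindered secondary alcohols.

Step 12
Reactants: 18 diol acetate
Product: 19 6,8-O-(di-tert-butylsilylene) derivative of 18
Conditions: tBu2Si(OTf)2, 2,6-lutidine, CH2Cl2, 0 °C
Reagents that add atoms: di-tert-butylsilyl bis(trifluoromethanesulfonate), CC(C)(C)[Si](OS(=O)(=O)C(F)(F)F)(OS(=O)(=O)C(F)(F)F)C(C)(C)C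
Why: Silylene protection of a syn-1,3-diol; the six-membered 1,3,2-dioxasilinane ties O6 to O8 and, through allylic strain against C12 and C13, should turn the C5 and C9 chains to the same face.

Step 13
Reactants: 19 silylene
Product: 21 C10 ketone (C9H2–C(=O)–C14H2OTBDPS), via diol 20 (not isolated)
Conditions: OsO4 (cat.), NaIO4, 2,6-lutidine, dioxane/H2O, 23 °C
Reagents that add atoms: osmium tetroxide, O=[Os](=O)(=O)=O; sodium periodate, [Na+].[O-]I(=O)(=O)=O
Why: Lemieux–Johnson oxidation should pick the unhindered 1,1-disubstituted alkene over the tetrasubstituted, fourfold allylically oxygenated C7=C11 alkene and the alkyne.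

Step 14
Reactants: 21 ketone
Product: 22 propargylic alcohol (C1–OH)
Conditions: DDQ, CH2Cl2/pH 7 buffer, 0 °C
Reagents that add atoms: none
Why: Oxidative cleavage of the 4-methoxybenzyl ether with DDQ leaves silyl ethers, silylene, acetate, ketone and oxirane intact.

Step 15
Reactants: 22 propargylic alcohol
Product: 23 (2Z)-allylic alcohol
Conditions: H2 (1 atm), Pd/CaCO3 poisoned with Pb(OAc)2, quinoline, EtOAc, 23 °C
Reagents that add atoms: none
Why: Lindlar semi-hydrogenation gives the Z alkene by syn addition of H2; it is placed this late so that the labile cis-vinyl oxirane appears only under neutral, amine-buffered conditions.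

Step 16
Reactants: 23 (2Z)-allylic alcohol
Product: 25 S-allyl tetrahydrothiophenium methanesulfonate, via allylic mesylate 24 (not isolated)
Conditions: (MeSO2)2O, iPr2NEt, CH2Cl2, −40 °C; then tetrahydrothiophene (excess), −40 → 0 °C
Reagents that add atoms: methanesulfonic anhydride, CS(=O)(=O)OS(C)(=O)=O; tetrahydrothiophene, C1CCSC1
Why: Mesylation of the primary allylic alcohol and direct SN2 displacement by the soft sulfide gives the sulfonium salt with a non-nucleophilic counter-ion; the low temperature should suppress participation of the cis-oxirane oxygen and Z/E scrambling.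

Step 17
Reactants: 25 keto-sulfonium salt
Product: 28 silylene-bridged macrocycle (ten-membered carbocycle with trans C1–C10 oxirane; 1R 4R 5S 6S 8S 10S), via sulfonium ylide 26 (not isolated), via betaine 27 (not isolated)
Conditions: Cs2CO3, MeCN, 0 → 23 °C, slow addition of 25, final concentration about 1 mM
Reagents that add atoms: none
Why: Proposed new method: carbonate removes the most acidic hydrogen (C1–H next to sulfonium and the C2=C3 alkene) to give ylide 26, whose α-carbon adds to the C10 ketone (10-exo-trig closure of the carbocycle) to give betaine 27, and the alkoxide then displaces tetrahydrothiophene anti-periplanar (3-exo-tet) to close the oxirane. The closest known reactions are the intermolecular epoxidation of ketones and aldehydes by allylic sulfonium ylides and intramolecular sulfonium-ylide epoxidations that close five- to seven-membered rings, while macrocyclic alkylations of allylic sulfide and sulfone anions at C1 of germacrane precursors show that this position tolerates ten-membered ring closure. C10 should be set by the silylene-bridged template: the syn O6–Si–O8 ring holds both chains on one face, the bulky C14H2OTBDPS group turns away from the di-tert-butylsilylene, and the carbonyl oxygen therefore ends cis to O8 (10S). C1 should follow from the ring: C2 and C9 both lie in the forming ring, only the betaine with C2 trans to C9 can reach the anti S/O arrangement without transannular clash, and inversion at C1 then gives the trans-oxirane (1R), reversible betaine formation letting misfit adducts revert. The step needs α- over γ-attack of the ylide (only the α-adduct can close to an oxirane), no 1,4-elimination into the C4–C5 oxirane (in the rotamer of least allylic strain about C3–C4 the C4–O bond lies near the nodal plane of the allyl ylide) and no base damage to the chain (O8 sits in the silylene as a poor leaving group β to the ketone, and C12 at the alcohol level removes the acidic butenolide γ-hydrogen). High dilution and slow addition are used to suppress intermolecular epoxidation.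

Step 18
Reactants: 28 macrocycle
Product: 29 macrocyclic triol (C6–OH / C8–OH / C12–OH free; C13–OAc; C14–OTBDPS)
Conditions: HF·pyridine, excess pyridine, THF, 0 °C
Reagents that add atoms: none
Why: Buffered fluoride desilylation should remove the silylene and the primary allylic TBS ether but not the hindered neopentyl-type TBDPS ether at C14, the pyridine buffer protecting the two vinyl oxiranes.

Step 19
Reactants: 29 triol
Product: 32 8-hydroxy butenolide (6,12-olide; C14–OTBDPS), via hydroxy aldehyde 30 (not isolated), via lactol 31 (not isolated)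
Conditions: TEMPO (cat.), PhI(OAc)2, CH2Cl2, 23 °C
Reagents that add atoms: none
Why: TEMPO/PhI(OAc)2 oxidative lactonisation of a Z-ene-1,4-diol: the primary allylic alcohol is oxidised to the aldehyde, the cis C6–OH closes the lactol (5-exo-trig) and this is oxidised to the butenolide, the secondary C8–OH reacting much more slowly and C6 keeping its configuration.

Step 20
Reactants: 32 8-hydroxy butenolide; 33 (R)-2-methylbutanoic acid
Product: 34 14-O-TBDPS ether of the target
Conditions: DCC, DMAP (cat.), CH2Cl2, 0 °C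
Reagents that add atoms: none
Why: Steglich esterification of the secondary allylic alcohol with the enantiopure acid; little DMAP and low temperature are used to avoid epimerising the acid α-centre and deprotonating the butenolide γ-position.

Step 21
Reactants: 34 silyl ether
Product: 35 target CNP0108300.1
Conditions: Bu4NF, AcOH (1:1), THF, 0 → 23 °C
Reagents that add atoms: none
Why: Acetic-acid-buffered fluoride cleaves the TBDPS ether under near-neutral conditions, so that the esters, the butenolide γ-hydrogen and the 1,10-epoxy-14-ol (Payne rearrangement) should not be disturbed.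

**Compound list**

1 | (Z)-3-iodobut-2-en-1-ol | C/C(I)=C/CO | starting material
2 | 4-methoxybenzyl propargyl ether (1-methoxy-4-[(prop-2-yn-1-yloxy)methyl]benzene) | C#CCOCc1ccc(OC)cc1 | starting material
3 | (Z)-6-[(4-methoxybenzyl)oxy]-3-methylhex-2-en-4-yn-1-ol | COc1ccc(COCC#C/C(C)=C\CO)cc1 | intermediate
4 | [(2S,3R)-3-{3-[(4-methoxybenzyl)oxy]prop-1-yn-1-yl}-3-methyloxiran-2-yl]methanol | COc1ccc(COCC#C[C@@]2(C)O[C@H]2CO)cc1 | intermediate
5 | (2R,3R)-3-{3-[(4-methoxybenzyl)oxy]prop-1-yn-1-yl}-3-methyloxirane-2-carbaldehyde | COc1ccc(COCC#C[C@@]2(C)O[C@H]2C=O)cc1 | intermediate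
6 | 2-methylprop-2-en-1-ol | C=C(C)CO | starting material
7 | tert-butyl[(2-methylprop-2-en-1-yl)oxy]diphenylsilane | C=C(C)CO[Si](c1ccccc1)(c1ccccc1)C(C)(C)C | intermediate
8 | ethyl glyoxylate | CCOC(=O)C=O | starting material
9 | ethyl (2S)-4-{[(tert-butyldiphenylsilyl)oxy]methyl}-2-hydroxypent-4-enoate | CCOC(=O)[C@@H](O)CC(=C)CO[Si](c1ccccc1)(c1ccccc1)C(C)(C)C | intermediate
10 | 3-[(tert-butyldimethylsilyl)oxy]propanoic acid | OC(=O)CCO[Si](C)(C)C(C)(C)C | starting material
11 | ethyl (2S)-2-({3-[(tert-butyldimethylsilyl)oxy]propanoyl}oxy)-4-{[(tert-butyldiphenylsilyl)oxy]methyl}pent-4-enoate | CCOC(=O)[C@@H](OC(=O)CCO[Si](C)(C)C(C)(C)C)CC(=C)CO[Si](c1ccccc1)(c1ccccc1)C(C)(C)C | intermediate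
12 | (5S)-3-{[(tert-butyldimethylsilyl)oxy]methyl}-5-(2-{[(tert-butyldiphenylsilyl)oxy]methyl}prop-2-en-1-yl)-4-hydroxyfuran-2(5H)-one | O=C1O[C@H](C(O)=C1CO[Si](C)(C)C(C)(C)C)CC(=C)CO[Si](c2ccccc2)(c2ccccc2)C(C)(C)C | intermediate
13 | 4-trifluoromethanesulfonate of 12 | O=C1O[C@H](C(OS(=O)(=O)C(F)(F)F)=C1CO[Si](C)(C)C(C)(C)C)CC(=C)CO[Si](c2ccccc2)(c2ccccc2)C(C)(C)C | intermediate
14 | alkenylchromium dichloride from 13 (CrCl2 on C7) | O=C1O[C@H](C([Cr](Cl)Cl)=C1CO[Si](C)(C)C(C)(C)C)CC(=C)CO[Si](c2ccccc2)(c2ccccc2)C(C)(C)C | intermediate (not isolated)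
15 | C6–C7 coupled butenolide with (6S)-OH, (4R,5S)-oxirane and (8S) centre (full name in step 9) | COc1ccc(COCC#C[C@@]2(C)O[C@H]2[C@@H](O)C2=C(CO[Si](C)(C)C(C)(C)C)C(=O)O[C@H]2CC(=C)CO[Si](c3ccccc3)(c3ccccc3)C(C)(C)C)cc1 | intermediate
16 | lactol of 15 (C13 hemiacetal) | COc1ccc(COCC#C[C@@]2(C)O[C@H]2[C@@H](O)C2=C(CO[Si](C)(C)C(C)(C)C)C(O)O[C@H]2CC(=C)CO[Si](c3ccccc3)(c3ccccc3)C(C)(C)C)cc1 | intermediate (not isolated)
17 | (4R,5S,6S,8S)-seco-triol: C6–OH, C8–OH, C13–OH; C12–OTBS cis to C6; C14–OTBDPS; C1–OPMB; C2≡C3; C10=CH2 | COc1ccc(COCC#C[C@@]2(C)O[C@H]2[C@@H](O)/C(=C(\CO[Si](C)(C)C(C)(C)C)CO)[C@@H](O)CC(=C)CO[Si](c3ccccc3)(c3ccccc3)C(C)(C)C)cc1 | intermediate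
18 | C13 acetate of 17 | COc1ccc(COCC#C[C@@]2(C)O[C@H]2[C@@H](O)/C(=C(\CO[Si](C)(C)C(C)(C)C)COC(C)=O)[C@@H](O)CC(=C)CO[Si](c3ccccc3)(c3ccccc3)C(C)(C)C)cc1 | intermediate
19 | 6,8-O-(di-tert-butylsilylene) derivative of 18 | COc1ccc(COCC#C[C@@]2(C)O[C@H]2[C@H]2O[Si](C(C)(C)C)(C(C)(C)C)O[C@@H](CC(=C)CO[Si](c3ccccc3)(c3ccccc3)C(C)(C)C)/C2=C(/CO[Si](C)(C)C(C)(C)C)COC(C)=O)cc1 | intermediate
20 | C10/C10-CH2 diol from 19 | COc1ccc(COCC#C[C@@]2(C)O[C@H]2[C@H]2O[Si](C(C)(C)C)(C(C)(C)C)O[C@@H](CC(O)(CO)CO[Si](c3ccccc3)(c3ccccc3)C(C)(C)C)/C2=C(/CO[Si](C)(C)C(C)(C)C)COC(C)=O)cc1 | intermediate (not isolated)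
21 | C10 ketone | COc1ccc(COCC#C[C@@]2(C)O[C@H]2[C@H]2O[Si](C(C)(C)C)(C(C)(C)C)O[C@@H](CC(=O)CO[Si](c3ccccc3)(c3ccccc3)C(C)(C)C)/C2=C(/CO[Si](C)(C)C(C)(C)C)COC(C)=O)cc1 | intermediate
22 | propargylic alcohol (C1–OH; C2≡C3) | OCC#C[C@@]2(C)O[C@H]2[C@H]2O[Si](C(C)(C)C)(C(C)(C)C)O[C@@H](CC(=O)CO[Si](c3ccccc3)(c3ccccc3)C(C)(C)C)/C2=C(/CO[Si](C)(C)C(C)(C)C)COC(C)=O | intermediate
23 | (2Z)-allylic alcohol | OC/C=C\[C@@]2(C)O[C@H]2[C@H]2O[Si](C(C)(C)C)(C(C)(C)C)O[C@@H](CC(=O)CO[Si](c3ccccc3)(c3ccccc3)C(C)(C)C)/C2=C(/CO[Si](C)(C)C(C)(C)C)COC(C)=O | intermediate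
24 | (2Z)-allylic methanesulfonate | CS(=O)(=O)OC/C=C\[C@@]2(C)O[C@H]2[C@H]2O[Si](C(C)(C)C)(C(C)(C)C)O[C@@H](CC(=O)CO[Si](c3ccccc3)(c3ccccc3)C(C)(C)C)/C2=C(/CO[Si](C)(C)C(C)(C)C)COC(C)=O | intermediate (not isolated)
25 | S-[(2Z)-allyl]tetrahydrothiophenium methanesulfonate (keto-sulfonium salt) | C1CC[S+](C1)C/C=C\[C@@]2(C)O[C@H]2[C@H]2O[Si](C(C)(C)C)(C(C)(C)C)O[C@@H](CC(=O)CO[Si](c3ccccc3)(c3ccccc3)C(C)(C)C)/C2=C(/CO[Si](C)(C)C(C)(C)C)COC(C)=O.CS(=O)(=O)[O-] | intermediate
26 | C1 sulfonium ylide | C1CC[S+](C1)[CH-]/C=C\[C@@]2(C)O[C@H]2[C@H]2O[Si](C(C)(C)C)(C(C)(C)C)O[C@@H](CC(=O)CO[Si](c3ccccc3)(c3ccccc3)C(C)(C)C)/C2=C(/CO[Si](C)(C)C(C)(C)C)COC(C)=O | intermediate (not isolated)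
27 | macrocyclic betaine (C10 alkoxide, C1 sulfonium) | CC(C)(C)[Si]1(C(C)(C)C)O[C@H]2C[C@]([O-])(CO[Si](c3ccccc3)(c3ccccc3)C(C)(C)C)[C@@H]([S+]3CCCC3)/C=C\[C@@]3(C)O[C@H]3[C@@H](O1)/C2=C(\CO[Si](C)(C)C(C)(C)C)COC(C)=O | intermediate (not isolated)
28 | (1R,4R,5S,6S,8S,10S)-silylene-bridged macrocycle: 1,10- and 4,5-oxiranes, (2Z)-alkene, C12–OTBS, C13–OAc, C14–OTBDPS | CC(C)(C)[Si]1(C(C)(C)C)O[C@H]2C[C@@]3(CO[Si](c4ccccc4)(c4ccccc4)C(C)(C)C)O[C@@H]3/C=C\[C@@]3(C)O[C@H]3[C@@H](O1)/C2=C(\CO[Si](C)(C)C(C)(C)C)COC(C)=O | intermediate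
29 | macrocyclic triol (C6–OH, C8–OH, C12–OH) | O[C@H]1C[C@@]2(CO[Si](c3ccccc3)(c3ccccc3)C(C)(C)C)O[C@@H]2/C=C\[C@@]2(C)O[C@H]2[C@@H](O)/C1=C(\CO)COC(C)=O | intermediate
30 | C12 hydroxy aldehyde | O[C@H]1C[C@@]2(CO[Si](c3ccccc3)(c3ccccc3)C(C)(C)C)O[C@@H]2/C=C\[C@@]2(C)O[C@H]2[C@@H](O)/C1=C(\C=O)COC(C)=O | intermediate (not isolated)
31 | C12 lactol | O[C@H]1C[C@@]2(CO[Si](c3ccccc3)(c3ccccc3)C(C)(C)C)O[C@@H]2/C=C\[C@@]2(C)O[C@H]2[C@H]2OC(O)C(COC(C)=O)=C12 | intermediate (not isolated)
32 | 8-hydroxy-6,12-olide (14-O-TBDPS) | O[C@H]1C[C@@]2(CO[Si](c3ccccc3)(c3ccccc3)C(C)(C)C)O[C@@H]2/C=C\[C@@]2(C)O[C@H]2[C@H]2OC(=O)C(COC(C)=O)=C12 | intermediate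
33 | (R)-2-methylbutanoic acid | CC[C@@H](C)C(=O)O | starting material
34 | 14-O-TBDPS ether of the target | CC[C@@H](C)C(=O)O[C@H]1C[C@@]2(CO[Si](c3ccccc3)(c3ccccc3)C(C)(C)C)O[C@@H]2/C=C\[C@@]2(C)O[C@H]2[C@H]2OC(=O)C(COC(C)=O)=C12 | intermediate
35 | CNP0108300.1 | CC[C@@H](C)C(=O)O[C@H]1C[C@@]2(CO)O[C@@H]2/C=C\[C@@]2(C)O[C@H]2[C@H]2OC(=O)C(COC(C)=O)=C12 | target

**Step count and risks**

Total: 21 steps. Longest linear sequence: 18 steps (6 → 35, steps 4–21); the C1–C6 branch (steps 1–3) joins at step 9.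

Most likely to fail:

1. Step 17 (proposed new method). What may go wrong: vinylogous 1,4-elimination of the ylide into the C4–C5 oxirane, intermolecular epoxidation giving oligomers, closure to the cis-oxirane or to the C10 epimer, and loss of the Z geometry in the ylide.

2. Step 7. What may go wrong: β-elimination of the silyloxy group from the C11 enolate, and deprotonation at C8 leading to loss of configuration or acyl migration (Chan rearrangement). Fallback, setting out from 9 and returning at 12: silylation (Et3SiCl, imidazole) gives the triethylsilyl ether F1. Crossed Claisen condensation of F1 with the lithium enolate of methyl 3-[(tert-butyldimethylsilyl)oxy]propanoate (LiN(iPr)2, THF, −78 °C) forms the C7–C11 bond intermolecularly and gives the β-keto ester F2. Mild removal of the triethylsilyl group (PPTS, MeOH, 0 °C) frees C8–OH, which lactonises onto the methyl ester to give 12.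

3. Step 9. What may go wrong: poor facial selectivity of the addition to the epoxy aldehyde (C6 epimers) and reductive opening of the epoxy aldehyde by CrCl2. Fallback, setting out from 15 (as the epimer mixture) and returning at 15: Dess–Martin oxidation converges both epimers to the epoxy ketone F3, and chelation-controlled reduction with Zn(BH4)2 (Et2O, −20 °C), known to give erythro epoxy alcohols from α,β-epoxy ketones, restores 15 with the (6S) configuration.

**Further compounds**

F1 | step 7 | triethylsilyl ether of 9 | CCOC(=O)[C@@H](O[Si](CC)(CC)CC)CC(=C)CO[Si](c1ccccc1)(c1ccccc1)C(C)(C)C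
F2 | step 7 | β-keto ester (C7 ketone, C13 methyl ester) | COC(=O)C(CO[Si](C)(C)C(C)(C)C)C(=O)[C@@H](O[Si](CC)(CC)CC)CC(=C)CO[Si](c1ccccc1)(c1ccccc1)C(C)(C)C
F3 | step 9 | C6 epoxy ketone from 15 | COc1ccc(COCC#C[C@@]2(C)O[C@H]2C(=O)C2=C(CO[Si](C)(C)C(C)(C)C)C(=O)O[C@H]2CC(=C)CO[Si](c3ccccc3)(c3ccccc3)C(C)(C)C)cc1
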